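## Structural features

Piscerythrinetin (15) is an isoflavone: benzene ring A is fused to the 4-pyranone ring C (a 4H-chromen-4-one), and aryl ring B is attached to C3 through the single bond C3–C1'. Ring A carries free hydroxyl groups at C5 and C7, which with O1 form a phloroglucinol pattern. Ring B is 1,3,4,5-tetrasubstituted, with methoxy groups at C3' and C4' and a 3-methylbut-2-enyl (prenyl) chain at C5'. The molecule has no stereocenter, so no stereocenters stand next to each other, and the prenyl alkene ends in two identical methyl groups, so there is no alkene geometry to set. The fragile parts are the prenyl group (acid turns it into a tertiary cation, hydrogen saturates it), the electron-rich ring A with its acidic 7-OH and nucleophilic C6 and C8, and C2 of the pyranone, which hard nucleophiles attack with ring opening. The real difficulty is selectivity of position and of functional group: the aryl group must sit at C3 with no coumarin or 2-aryl isomer, the prenyl chain must go to C5' although ring A is the more nucleophilic ring, and the ring A oxygens must be freed while the ring B oxygens stay methylated. The key step uses the local twofold symmetry of ring A before closure: in a 3,5-dioxygenated aryl ether the two carbons ortho to the future O1 (the future C4a and C8) are equivalent and activated by all three oxygens, so making C4–C4a last poses no regiochemical choice.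

## Logic of the disconnections

15 is cut at the C5'–CH2 bond into 13 and 14. The prenyl group is the most acid-sensitive part of the target, so it enters last, after all Lewis acid chemistry. This leaves 13 with only robust groups, and 14 is purchased. The forward coupling must deliver the allylic unit through its primary carbon under neutral conditions and tolerate two free phenols and the pyranone.

13 is traced to 12 by restoring the two O–benzyl bonds on ring A. The ring A oxygens must be masked during the acylation, and benzyl is the ether that can later be cleaved beside methyl ethers and an aryl bromide. The forward cleavage must work without hydrogen, must leave the methoxy groups alone, and must trap the benzyl cations before they alkylate C6 or C8. Doing this before the coupling keeps the Lewis acid away from the alkene.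

12 is opened at the C4–C4a bond to 10, the forward reaction passing through 11. The cut is made here because ring A is symmetric at this stage, and because O1–C2, C2=C3 and C3–C1' already exist, so neither a coumarin nor a 2-aryl isomer can form. A bicyclic chromone becomes an acyclic acrylic acid that links two simple arenes. The forward step needs activation strong enough to acylate the arene yet mild enough for the benzyl ethers, and the carbonyl and aryloxy groups must be cis or able to become cis. Bromine stands in for the prenyl group.

10 is traced to 9 by changing the acid into its methyl ester. The ester is needed for the enolate chemistry that builds C2. The forward hydrolysis must occur at the acyl carbon without displacing the aryloxy group from C3.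

9 is cut at the O1–C2 bond into 7 and 8. This joins the ring A half to the ring B half in one step, and 8 is purchased and symmetric. The phenoxide must attack through oxygen, at carbon rather than at sulfur, and the geometry should be retained as far as possible.

7 is traced to 6 by cutting the O–S bond. The enol oxygen becomes a leaving group. Lithium chelation in the forward step is meant to set the Z geometry, so that the ring closure does not depend entirely on later isomerization.

6 is cut at the C2–C3 bond (chromone numbering) into 4 and 5. C2 then comes from the simplest one-carbon ester. Only 4 can enolize, so the crossed condensation has one outcome.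

4 is traced through 3 to 1 and 2 by cutting the bond between the benzylic carbon and the carboxyl carbon (C3–C4 of the chromone). 1 is the purchased arene in which bromine and both methoxy groups are already correctly placed. The homologation takes two steps and must leave the aryl bromide and the methyl ethers untouched.

## Other disconnections considered

Alternative 1: The cut lies in ring B, at C3'–C4' and C5'–C6'. It gives a chromone bearing a 3-methoxy-2-pyrone at C3 (A2) and an alkynyl methyl ether that already carries the prenyl chain (A3).
- Forward step: heating A2 with A3 would give a bridged bicyclic lactone by [4+2] cycloaddition, which would lose CO2 in a retro-[4+2] step and leave the benzene ring of A1. Acidic removal of the methoxymethyl groups would then give 15.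
- In favour: both new ring B bonds and the whole substitution pattern arise in one operation. The prenyl group arrives inside a building block, so there is no allyl-transfer regiochemistry and no organotin reagent, and ring A never meets a Lewis acid.
- Against: ring B of 15 is an ordinary benzene that can be bought with its substituents in place, so building it de novo solves a problem that is absent here. A2 needs a chromone–pyrone coupling of its own and A3 is a sensitive ynol ether. The 3-methoxy group makes the pyrone a reluctant diene, so high temperature would be needed. The regiochemistry rests on matching the nucleophilic alkyne carbon with C6 of the pyrone, which is a polarity preference and not a structural necessity.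
- Comparison: on structure the alternative is the equal of the chosen plan in convergence, and it is the better one in carrying the prenyl group through without a late cross-coupling. On mechanism it is neutral and pericyclic, which is gentler, but it is less secure in regiochemistry than a closure with only one possible site. On step economy it is worse, because of fragment preparation and a final acidic deprotection next to the prenyl group.

Alternative 2: The cut lies in ring A, at C4a–C8a, and unravels the phloroglucinol ring to the linear triketo ester A5.
- Forward step: methoxide (KOH in methanol, or Mg(OMe)2) would deprotonate C6 of A5, and intramolecular Claisen condensation onto the ester carbon followed by enolization would give the acylphloroglucinol A4. A one-carbon electrophile would then close ring C onto either of the two equivalent ortho hydroxyl groups and give 15 directly.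
- In favour: the plan follows the biosynthetic folding, needs no protecting group, and delivers the 5,7-hydroxyl groups as such. The symmetry of ring A serves it just as it serves the chosen plan.
- Against: A5 can fold in other ways. C2 can attack the C7 ketone in an aldol closure, an enol oxygen can attack the ester to give a hydroxypyrone, and the benzylic C8 can enolize. The Claisen mode must therefore be imposed by base and counterion and is not enforced by the structure. A5 has to be assembled by polyanion acylation with the prenyl group already attached, which needs the same kind of cross-coupling as the chosen route. Ring A is also available intact by purchase, so making it from a chain is extra work.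
- Comparison: on structure both plans exploit the same symmetry, and the alternative is the better one in needing no protection. On mechanism the chosen electrophilic closure has one possible outcome, whereas the carbanion folding has several. On step economy the alternative is about equal on paper, and that only if the folding is selective.

Alternative 3: The cut removes both ring C bonds at once, C3–C4 and O1–C2, and gives salicylaldehyde A7 and arylsilylalkyne A8.
- Forward step: with [Cp*RhCl2]2 (trivalent rhodium) and Cu(OAc)2 (divalent copper) as oxidant, phenoxide-directed activation of the aldehyde C–H bond would give an acyl rhodacycle. Alkyne insertion and C–O reductive elimination would give the 2-silylchromone A6. Protodesilylation and removal of the methoxymethyl groups would follow.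
- In favour: two bonds and ring C would form in one catalytic step from two fragments of similar size, no acid is involved, and the silyl group would steer the aryl group to C3 and then leave without trace.
- Against: the insertion regiochemistry depends on a steric and electronic bias of the alkyne. The formyl group of A7 is flanked by two oxygen substituents. The prenyl alkene of A8 would be exposed to an electrophilic rhodium centre and a copper oxidant at elevated temperature, where allylic C–H activation or alkene migration is conceivable. A8 needs two selective couplings on a dihalogenated ring B precursor, and two further steps follow the annulation, one of them acidic and next to the prenyl group.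
- Comparison: on structure the alternative is more convergent, which is a point where it is the better plan. On mechanism it avoids Lewis acids, where it is the equal or the better plan for the protecting groups, but its regiochemistry is steered by a substituent whereas the chosen plan relies on symmetry. On step economy it is roughly equal in count but depends more on precious metal and on oxidative conditions beside an alkene.

Key step: step 7

Remark on the chemistry: 10 and 12 map onto the target atom for atom (carboxyl carbon = C4, benzylic carbon = C3, former formyl carbon = C2, phenol oxygen = O1); in 7, 9, 10 and 11 the descriptor Z means that the carbonyl group and the oxygen at C3 are cis, which is the arrangement that closes ring C, and any E isomer that forms alongside is carried on because step 7 equilibrates the push-pull alkene.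

## Route

Step 1
Reactants: 1 3-bromo-4,5-dimethoxybenzaldehyde; 2 methyl (methylsulfanyl)methyl sulfoxide
Product: 3 1-bromo-2,3-dimethoxy-5-[(E)-2-(methylsulfinyl)-2-(methylsulfanyl)ethenyl]benzene (racemic at sulfur)
Conditions: BnMe3NOH (40% in MeOH, cat.), THF, reflux
Reagents that add atoms: none
Why: Knoevenagel-type condensation; the methylene between the sulfanyl and sulfinyl groups is acidic enough for the ammonium hydroxide, and the non-enolizable aryl aldehyde can only condense. The alkene geometry (drawn E) is of no consequence because the double bond is consumed in step 2.

Step 2
Reactants: 3 1-bromo-2,3-dimethoxy-5-[(E)-2-(methylsulfinyl)-2-(methylsulfanyl)ethenyl]benzene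
Product: 4 methyl 2-(3-bromo-4,5-dimethoxyphenyl)acetate
Conditions: HCl (g), MeOH, 0 °C to rt
Reagents that add atoms: methanol, CO
Why: Acid-promoted methanolysis of a ketene dithioacetal S-oxide; protonation at the benzylic carbon gives a sulfur-stabilized cation that takes up methanol and sheds both sulfur groups as dimethyl disulfide, which leaves the arylacetic ester. This is the established one-carbon homologation of aryl aldehydes to arylacetates, and the aryl bromide and methyl ethers are inert to it.

Step 3
Reactants: 4 methyl 2-(3-bromo-4,5-dimethoxyphenyl)acetate; 5 methyl formate
Product: 6 methyl (Z)-2-(3-bromo-4,5-dimethoxyphenyl)-3-hydroxyprop-2-enoate (hydrogen-bonded enol of the α-formyl ester)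
Conditions: NaH, THF, 0 °C to rt; then aq. HCl
Reagents that add atoms: none
Why: Crossed Claisen condensation; the ester enolate attacks the non-enolizable formate, and deprotonation of the acidic formyl ester drives the equilibrium. The product is handled as its enol and used without long storage.

Step 4
Reactants: 6 methyl (Z)-2-(3-bromo-4,5-dimethoxyphenyl)-3-hydroxyprop-2-enoate
Product: 7 methyl (Z)-2-(3-bromo-4,5-dimethoxyphenyl)-3-[(4-methylphenyl)sulfonyloxy]prop-2-enoate
Conditions: TsCl, N-methylimidazole, LiOH, MeCN, 0 °C to rt
Reagents that add atoms: p-toluenesulfonyl chloride, Cc1ccc(cc1)S(Cl)(=O)=O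
Why: O-Sulfonylation of the enolate by the N-sulfonylimidazolium species; lithium chelation between the enolate oxygen and the ester carbonyl holds the oxygen cis to the ester, so the Z enol tosylate should be trapped.

Step 5
Reactants: 7 methyl (Z)-2-(3-bromo-4,5-dimethoxyphenyl)-3-[(4-methylphenyl)sulfonyloxy]prop-2-enoate; 8 3,5-bis(benzyloxy)phenol
Product: 9 methyl (Z)-3-[3,5-bis(benzyloxy)phenoxy]-2-(3-bromo-4,5-dimethoxyphenyl)prop-2-enoate
Conditions: K2CO3, DMF, 0 °C to rt
Reagents that add atoms: none
Why: Addition–elimination (nucleophilic vinylic substitution); the phenoxide adds to the β-carbon of the acrylate and the stabilized ester enolate expels tosylate, normally faster than C–C rotation, so the Z geometry should largely be retained. The O1–C2 bond is made here, before ring C exists.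

Step 6
Reactants: 9 methyl (Z)-3-[3,5-bis(benzyloxy)phenoxy]-2-(3-bromo-4,5-dimethoxyphenyl)prop-2-enoate
Product: 10 (Z)-3-[3,5-bis(benzyloxy)phenoxy]-2-(3-bromo-4,5-dimethoxyphenyl)prop-2-enoic acid
Conditions: LiOH·H2O, THF/H2O, rt to 40 °C; then aq. HCl to pH 3
Reagents that add atoms: water (delivered as LiOH·H2O), O
Why: Saponification; methanol is left out so that no alkoxide can exchange the aryloxy group at C3, and once the carboxylate has formed the acrylate no longer accepts nucleophiles at C3. Benzyl ethers, methyl ethers and the aryl bromide are inert to LiOH at this temperature.

Step 7
Reactants: 10 (Z)-3-[3,5-bis(benzyloxy)phenoxy]-2-(3-bromo-4,5-dimethoxyphenyl)prop-2-enoic acid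
Product: 12 5,7-bis(benzyloxy)-3-(3-bromo-4,5-dimethoxyphenyl)chromen-4-one, via acid chloride 11 (not isolated)
Conditions: (COCl)2, DMF (cat.), CH2Cl2, 0 °C; then SnCl4, CH2Cl2, −78 to 0 °C
Reagents that add atoms: none
Why: Oxalyl chloride with catalytic DMF turns the acid into acyl chloride 11, which has no α-hydrogen and so cannot form a ketene. SnCl4 polarizes or ionizes the C–Cl bond, and the acyl carbon is attacked by the ring A carbon ortho to the vinyl ether oxygen, a carbon that is also ortho to one benzyloxy group and para to the other; loss of a proton from the arenium ion gives the pyranone, an intramolecular Friedel–Crafts acylation whose closest known type is the acid-mediated cyclization of 3-aryloxyacrylic acids to chromones. Ring C closes in the 6-exo-trig mode, with the carbonyl oxygen outside the new ring, and no stereocenter is formed. Regioselectivity is secured by the substrate: the two carbons that can reach the acyl carbon are related by the symmetry of ring A, the carbon between the two benzyloxy groups cannot reach it, and closure onto ring B would require a four-membered ring. The Z isomer closes directly, and any E isomer equilibrates through the Lewis acid complex, in which the C2–C3 bond has single-bond character. Because O1–C2 is already in place a coumarin cannot form, and the bromine is inert where a prenyl group would not be. Low temperature and about one equivalent of SnCl4 are chosen to spare the benzyl ethers; if the chelated 5-O-benzyl group is partly lost, that material still converges on 13 in step 8.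

Step 8
Reactants: 12 5,7-bis(benzyloxy)-3-(3-bromo-4,5-dimethoxyphenyl)chromen-4-one
Product: 13 3-(3-bromo-4,5-dimethoxyphenyl)-5,7-dihydroxychromen-4-one
Conditions: BCl3, C6HMe5, CH2Cl2, −78 °C; then H2O
Reagents that add atoms: none
Why: Lewis acid debenzylation; BCl3 coordinates the ether oxygens (the 5-O first, helped by the C4 carbonyl) and pentamethylbenzene intercepts the benzyl cations, which prevents C-benzylation of ring A. At −78 °C the aryl methyl ethers, including the hindered one at C4', and the aryl bromide should stay intact, and no alkene is present yet.

Step 9
Reactants: 13 3-(3-bromo-4,5-dimethoxyphenyl)-5,7-dihydroxychromen-4-one; 14 tributyl(3-methylbut-2-enyl)stannane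
Product: 15 piscerythrinetin, 5,7-dihydroxy-3-[3,4-dimethoxy-5-(3-methylbut-2-enyl)phenyl]chromen-4-one
Conditions: Pd(PPh3)4 (zerovalent palladium), DMF, 100 °C, degassed
Reagents that add atoms: none
Why: Stille coupling; oxidative addition of zerovalent palladium into the C5'–Br bond, transmetalation with the allylic stannane and reductive elimination at the less hindered primary carbon should give the linear prenyl arene. The conditions are neutral, so the free phenols, the pyranone and the new alkene are not endangered.

## Compound list

1 | 3-bromo-4,5-dimethoxybenzaldehyde | COc1cc(C=O)cc(Br)c1OC | starting material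
2 | methyl (methylsulfanyl)methyl sulfoxide, (methylsulfinyl)(methylsulfanyl)methane | CSCS(C)=O | starting material
3 | 1-bromo-2,3-dimethoxy-5-[(E)-2-(methylsulfinyl)-2-(methylsulfanyl)ethenyl]benzene, racemic at sulfur | CS(=O)/C(SC)=C/c1cc(OC)c(OC)c(Br)c1 | intermediate
4 | methyl 2-(3-bromo-4,5-dimethoxyphenyl)acetate | COC(=O)Cc1cc(OC)c(OC)c(Br)c1 | intermediate
5 | methyl formate | COC=O | starting material
6 | methyl (Z)-2-(3-bromo-4,5-dimethoxyphenyl)-3-hydroxyprop-2-enoate | COC(=O)/C(=C\O)c1cc(OC)c(OC)c(Br)c1 | intermediate
7 | methyl (Z)-2-(3-bromo-4,5-dimethoxyphenyl)-3-[(4-methylphenyl)sulfonyloxy]prop-2-enoate | COC(=O)/C(=C\OS(=O)(=O)c1ccc(C)cc1)c1cc(OC)c(OC)c(Br)c1 | intermediate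
8 | 3,5-bis(benzyloxy)phenol | Oc1cc(OCc2ccccc2)cc(OCc2ccccc2)c1 | starting material
9 | methyl (Z)-3-[3,5-bis(benzyloxy)phenoxy]-2-(3-bromo-4,5-dimethoxyphenyl)prop-2-enoate | COC(=O)/C(=C\Oc1cc(OCc2ccccc2)cc(OCc2ccccc2)c1)c1cc(OC)c(OC)c(Br)c1 | intermediate
10 | (Z)-3-[3,5-bis(benzyloxy)phenoxy]-2-(3-bromo-4,5-dimethoxyphenyl)prop-2-enoic acid | O=C(O)/C(c1cc(OC)c(OC)c(Br)c1)=C\Oc1cc(OCc2ccccc2)cc(OCc2ccccc2)c1 | intermediate
11 | (Z)-3-[3,5-bis(benzyloxy)phenoxy]-2-(3-bromo-4,5-dimethoxyphenyl)prop-2-enoyl chloride | O=C(Cl)/C(c1cc(OC)c(OC)c(Br)c1)=C\Oc1cc(OCc2ccccc2)cc(OCc2ccccc2)c1 | intermediate (not isolated)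
12 | 5,7-bis(benzyloxy)-3-(3-bromo-4,5-dimethoxyphenyl)chromen-4-one | COc1cc(-c2coc3cc(OCc4ccccc4)cc(OCc4ccccc4)c3c2=O)cc(Br)c1OC | intermediate
13 | 3-(3-bromo-4,5-dimethoxyphenyl)-5,7-dihydroxychromen-4-one | COc1cc(-c2coc3cc(O)cc(O)c3c2=O)cc(Br)c1OC | intermediate
14 | tributyl(3-methylbut-2-enyl)stannane | CCCC[Sn](CCCC)(CCCC)CC=C(C)C | starting material
15 | piscerythrinetin, 5,7-dihydroxy-3-[3,4-dimethoxy-5-(3-methylbut-2-enyl)phenyl]chromen-4-one | COc1cc(-c2coc3cc(O)cc(O)c3c2=O)cc(CC=C(C)C)c1OC | target

## Step count and least certain steps

Total step count: 9. Longest linear sequence: 9 steps, from 1 to 15; 2, 5, 8 and 14 are purchased and enter directly.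

Step 7 (key step). The most likely failure is Lewis acid cleavage of the benzyl ethers followed by re-attachment of benzyl cations to carbon of the electron-rich ring. A second risk is slow closure if much E isomer is present and the acyl chloride decomposes before it equilibrates. The fallback sets out from 4 and comes back at 13, and it replaces the ring closure at C4–C4a by an intermolecular acylation followed by insertion of C2.
- Saponification of 4 (LiOH, THF/H2O, then aq. HCl) gives 2-(3-bromo-4,5-dimethoxyphenyl)acetic acid F1.
- C-Acylation of phloroglucinol with F1 in BF3·OEt2 at about 85 °C gives 2-(3-bromo-4,5-dimethoxyphenyl)-1-(2,4,6-trihydroxyphenyl)ethanone F2.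
- Treatment of F2 with DMF, BF3·OEt2 and MsCl at about 70 °C formylates the methylene group and closes ring C onto either of the two equivalent ortho hydroxyl groups, which gives 13 with no protecting group to remove.

Step 9. The likely failures are allylic transposition during transmetalation or reductive elimination, which would attach the chain through its tertiary carbon, protonolysis of the allylic stannane by the acidic 7-OH, and slow oxidative addition at the hindered, electron-rich C–Br bond. The fallback sets out from 13 and comes back at 15.
- Stille coupling of 13 with allyltributylstannane (Pd(PPh3)4, DMF, 100 °C) gives 3-[3,4-dimethoxy-5-(prop-2-enyl)phenyl]-5,7-dihydroxychromen-4-one F3, for which both allyl termini lead to the same product.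
- Olefin cross-metathesis of F3 with excess 2-methylbut-2-ene (second-generation Grubbs catalyst, (H2IMes)(PCy3)Cl2Ru=CHPh, CH2Cl2, 40 °C) then builds the trisubstituted alkene and gives 15.

Step 5. The likely failures are sulfonyl transfer (attack of the phenoxide at sulfur, which returns the enolate of 6), attack through a ring carbon of the ambident phenoxide, and loss of geometry by reversible addition of a second phenoxide. The fallback sets out from 6 and comes back at 9.
- Chlorodehydroxylation of the enol 6 with oxalyl chloride and catalytic DMF (CH2Cl2, 0 °C to rt) gives methyl (Z)-2-(3-bromo-4,5-dimethoxyphenyl)-3-chloroprop-2-enoate F4; either geometry serves.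
- The phenoxide of 8 (K2CO3, DMF) displaces the chloride by addition–elimination with no sulfur electrophile present and gives 9.

Step 6. The likely failures are conjugate attack of hydroxide at C3 with expulsion of the aryloxide, which cleaves the vinyl ether, and sluggish hydrolysis of a hindered, electron-rich ester. The fallback sets out from 4 and comes back at 10, and it replaces hydrolysis by acidolysis of a tert-butyl ester.
- 2-(3-Bromo-4,5-dimethoxyphenyl)acetic acid F1, made from 4 as under step 7, is esterified with 2-methylpropene and catalytic H2SO4 to tert-butyl 2-(3-bromo-4,5-dimethoxyphenyl)acetate F5.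
- Formylation as in step 3 gives tert-butyl (Z)-2-(3-bromo-4,5-dimethoxyphenyl)-3-hydroxyprop-2-enoate F6.
- Tosylation as in step 4 gives tert-butyl (Z)-2-(3-bromo-4,5-dimethoxyphenyl)-3-[(4-methylphenyl)sulfonyloxy]prop-2-enoate F7.
- Exchange with 8 as in step 5 gives tert-butyl (Z)-3-[3,5-bis(benzyloxy)phenoxy]-2-(3-bromo-4,5-dimethoxyphenyl)prop-2-enoate F8.
- Trifluoroacetic acid in CH2Cl2 at 0 °C then removes the tert-butyl group as 2-methylpropene and gives 10 with no nucleophile present.

## Further compounds

F1 | step 7 | 2-(3-bromo-4,5-dimethoxyphenyl)acetic acid | OC(=O)Cc1cc(OC)c(OC)c(Br)c1
F2 | step 7 | 2-(3-bromo-4,5-dimethoxyphenyl)-1-(2,4,6-trihydroxyphenyl)ethanone | COc1cc(CC(=O)c2c(O)cc(O)cc2O)cc(Br)c1OC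
F3 | step 9 | 3-[3,4-dimethoxy-5-(prop-2-enyl)phenyl]-5,7-dihydroxychromen-4-one | COc1cc(-c2coc3cc(O)cc(O)c3c2=O)cc(CC=C)c1OC
F4 | step 5 | methyl (Z)-2-(3-bromo-4,5-dimethoxyphenyl)-3-chloroprop-2-enoate | COC(=O)/C(=C\Cl)c1cc(OC)c(OC)c(Br)c1
F5 | step 6 | tert-butyl 2-(3-bromo-4,5-dimethoxyphenyl)acetate | CC(C)(C)OC(=O)Cc1cc(OC)c(OC)c(Br)c1
F6 | step 6 | tert-butyl (Z)-2-(3-bromo-4,5-dimethoxyphenyl)-3-hydroxyprop-2-enoate | CC(C)(C)OC(=O)/C(=C\O)c1cc(OC)c(OC)c(Br)c1
F7 | step 6 | tert-butyl (Z)-2-(3-bromo-4,5-dimethoxyphenyl)-3-[(4-methylphenyl)sulfonyloxy]prop-2-enoate | CC(C)(C)OC(=O)/C(=C\OS(=O)(=O)c1ccc(C)cc1)c1cc(OC)c(OC)c(Br)c1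
F8 | step 6 | tert-butyl (Z)-3-[3,5-bis(benzyloxy)phenoxy]-2-(3-bromo-4,5-dimethoxyphenyl)prop-2-enoate | CC(C)(C)OC(=O)/C(=C\Oc1cc(OCc2ccccc2)cc(OCc2ccccc2)c1)c1cc(OC)c(OC)c(Br)c1
A1 | alternative 1 | 5,7-bis(methoxymethoxy)-3-[3,4-dimethoxy-5-(3-methylbut-2-enyl)phenyl]chromen-4-one | COCOc1cc(OCOC)c2c(c1)occ(-c1cc(OC)c(OC)c(CC=C(C)C)c1)c2=O
A2 | alternative 1 | 3-(5-methoxy-6-oxopyran-3-yl)-5,7-bis(methoxymethoxy)chromen-4-one | COCOc1cc(OCOC)c2c(c1)occ(-c1coc(=O)c(OC)c1)c2=O
A3 | alternative 1 | 1-methoxy-5-methylhex-4-en-1-yne | COC#CCC=C(C)C
A4 | alternative 2 | 2-[3,4-dimethoxy-5-(3-methylbut-2-enyl)phenyl]-1-(2,4,6-trihydroxyphenyl)ethanone | COc1cc(CC(=O)c2c(O)cc(O)cc2O)cc(CC=C(C)C)c1OC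
A5 | alternative 2 | methyl 8-[3,4-dimethoxy-5-(3-methylbut-2-enyl)phenyl]-3,5,7-trioxooctanoate | COC(=O)CC(=O)CC(=O)CC(=O)Cc1cc(OC)c(OC)c(CC=C(C)C)c1
A6 | alternative 3 | 5,7-bis(methoxymethoxy)-3-[3,4-dimethoxy-5-(3-methylbut-2-enyl)phenyl]-2-(trimethylsilyl)chromen-4-one | COCOc1cc(OCOC)c2c(c1)oc([Si](C)(C)C)c(-c1cc(OC)c(OC)c(CC=C(C)C)c1)c2=O
A7 | alternative 3 | 2-hydroxy-4,6-bis(methoxymethoxy)benzaldehyde | COCOc1cc(O)c(C=O)c(OCOC)c1
A8 | alternative 3 | {[3,4-dimethoxy-5-(3-methylbut-2-enyl)phenyl]ethynyl}trimethylsilane | COc1cc(C#C[Si](C)(C)C)cc(CC=C(C)C)c1OC
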